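**Plan**

1. Retrosynthetic cuts, in order: the pyran O1–C8a bond (B-ring C3'–O); the C2'–side-chain bond (2'-bromide + 2-methylbut-3-yn-2-ol); the chromone O1–C2 and C3–C1' bonds (acetal cyclisation, chalcone 1,2-aryl shift); the chalcone C=C (aldol of resacetophenone and 6-bromovanillin).
2. Enabling feature: the pyran oxygen sits on B-ring carbon C3' (chromene C8a), ortho to the free C4' phenol (chromene 8-OH) and next to the alkenyl-bearing C2' (chromene C4a). A vanillin-type ring lacking that oxygen can therefore gain it when the oxidised phenol is captured at C3' by a cis-tethered tertiary alcohol.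
3. Forward order: the chromone ring is built first (Claisen–Schmidt, oxidative aryl shift, acid cyclisation that also removes both MOM groups). The C5 side chain follows (Sonogashira, Lindlar), and the dimethylpyran ring closes last, giving the target directly with no protecting group left to remove.
4. Stereochemistry: the target has no stereocentre. The only stereo-element of the route is the Z alkene of the cyclisation precursor, set by syn semi-hydrogenation; it holds the hydroxyl over C3'.

Key step: step 8

Assumption: the target is achiral, so no enantiocontrol is needed; sp3 centres that appear in passing (the β-keto acetal and the dienone tautomer) are racemic and are erased in the next event.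

**Step 1**
Reactants: 1 1-(2,4-dihydroxyphenyl)ethan-1-one (resacetophenone)
Product: 2 1-[2-hydroxy-4-(methoxymethoxy)phenyl]ethan-1-one
Conditions: MOMCl (1.05 equiv), K2CO3, acetone, 0 °C → rt
Reagents that add atoms: chloromethyl methyl ether, COCCl
Why: Williamson-type O-alkylation in which the 2-OH, hydrogen-bonded to the acetyl carbonyl, stays untouched and only the 4-phenoxide is alkylated.

**Step 2**
Reactants: 3 2-bromo-4-hydroxy-5-methoxybenzaldehyde (6-bromovanillin)
Product: 4 2-bromo-5-methoxy-4-(methoxymethoxy)benzaldehyde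
Conditions: MOMCl (1.2 equiv), K2CO3, acetone, 0 °C → rt
Reagents that add atoms: chloromethyl methyl ether, COCCl
Why: Williamson O-alkylation (MOM protection) of the only phenol, giving an acetal ether that withstands the hydroxide of step 3 and masks the phenol from the oxidant of step 4.

**Step 3**
Reactants: 2 1-[2-hydroxy-4-(methoxymethoxy)phenyl]ethan-1-one; 4 2-bromo-5-methoxy-4-(methoxymethoxy)benzaldehyde
Product: 5 (E)-3-[2-bromo-5-methoxy-4-(methoxymethoxy)phenyl]-1-[2-hydroxy-4-(methoxymethoxy)phenyl]prop-2-en-1-one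
Conditions: KOH (50 % aq, excess), EtOH, 0 °C → rt; cold dilute AcOH to pH 5
Reagents that add atoms: none
Why: Claisen–Schmidt condensation of the acetophenone enolate with the non-enolisable aldehyde, where E1cB dehydration gives the E enone and the chelated 2'-phenoxide does not cyclise at room temperature.

**Step 4**
Reactants: 5 (E)-3-[2-bromo-5-methoxy-4-(methoxymethoxy)phenyl]-1-[2-hydroxy-4-(methoxymethoxy)phenyl]prop-2-en-1-one
Product: 6 2-[2-bromo-5-methoxy-4-(methoxymethoxy)phenyl]-1-[2-hydroxy-4-(methoxymethoxy)phenyl]-3,3-dimethoxypropan-1-one (racemic; used crude after filtration of the thallium(I) salt)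
Conditions: Tl(NO3)3·3H2O (1.1 equiv), MeOH–HC(OMe)3 3:1, rt
Reagents that add atoms: methanol, CO
Why: Thallium(III) nitrate oxidative rearrangement of a 2'-hydroxychalcone, in which methoxythallation of the enone is followed by 1,2-migration of the B-ring aryl group (activated by its para acetal oxygen) with loss of Tl(I) and trapping of the oxocarbenium ion by methanol as the dimethyl acetal.

**Step 5**
Reactants: 6 2-[2-bromo-5-methoxy-4-(methoxymethoxy)phenyl]-1-[2-hydroxy-4-(methoxymethoxy)phenyl]-3,3-dimethoxypropan-1-one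
Product: 7 3-(2-bromo-4-hydroxy-5-methoxyphenyl)-7-hydroxy-4H-chromen-4-one
Conditions: 10 % aq HCl, MeOH–THF, 60 °C
Reagents that add atoms: none
Why: Acid-catalysed cyclocondensation of the 2-hydroxyphenyl β-keto acetal (phenol capture of the oxocarbenium ion, then elimination of methanol) closes the 4H-chromen-4-one, and the same acid hydrolyses both methoxymethyl acetals.

**Step 6**
Reactants: 7 3-(2-bromo-4-hydroxy-5-methoxyphenyl)-7-hydroxy-4H-chromen-4-one; 8 2-methylbut-3-yn-2-ol (3 equiv)
Product: 9 7-hydroxy-3-[4-hydroxy-2-(3-hydroxy-3-methylbut-1-yn-1-yl)-5-methoxyphenyl]-4H-chromen-4-one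
Conditions: Pd(PhCN)2Cl2 (5 mol %), t-Bu3P·HBF4 (10 mol %), CuI (5 mol %), i-Pr2NH (4 equiv), DMF, 50 °C, degassed
Reagents that add atoms: none
Why: Sonogashira coupling in which the bulky electron-rich phosphine lets Pd(0) insert into the electron-rich, ortho-substituted C–Br bond under mild conditions, the phenols are tolerated as ammonium salts, and the hindered amine does not add to C2 of the chromone.

**Step 7**
Reactants: 9 7-hydroxy-3-[4-hydroxy-2-(3-hydroxy-3-methylbut-1-yn-1-yl)-5-methoxyphenyl]-4H-chromen-4-one
Product: 10 7-hydroxy-3-{4-hydroxy-2-[(Z)-3-hydroxy-3-methylbut-1-en-1-yl]-5-methoxyphenyl}-4H-chromen-4-one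
Conditions: H2 (1 atm), Lindlar catalyst (Pd/CaCO3–Pb), quinoline, EtOAc–MeOH, rt, stopped after 1 equiv H2
Reagents that add atoms: none
Why: Lindlar semi-hydrogenation, where syn delivery of hydrogen on the poisoned palladium surface sets the Z alkene, while the chromone C2=C3 bond, the phenols and the tertiary alcohol are inert and quinoline suppresses over-reduction.

**Step 8**
Reactants: 10 7-hydroxy-3-{4-hydroxy-2-[(Z)-3-hydroxy-3-methylbut-1-en-1-yl]-5-methoxyphenyl}-4H-chromen-4-one
Product: 12 7-hydroxy-3-(8-hydroxy-7-methoxy-2,2-dimethyl-2H-chromen-5-yl)-4H-chromen-4-one (target), via 7-hydroxy-3-(7-methoxy-2,2-dimethyl-8-oxo-8,8a-dihydro-2H-chromen-5-yl)-4H-chromen-4-one (2,4-cyclohexadienone tautomer) 11 (not isolated)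
Conditions: PhI(OAc)2 (1.0 equiv, slow addition), NaHCO3 (powder), 4 Å MS, CH2Cl2–(CF3)2CHOH 4:1, 0.01 M, −40 → 0 °C
Reagents that add atoms: none
Why: Proposed new method: ligand exchange of the electron-rich C4' guaiacol hydroxyl onto iodine(III) (the 7-OH sits on a vinylogous-acid ring too electron-poor to be oxidised) and loss of PhI give a phenoxonium ion with positive charge at C1', C3' and C5'; the tertiary hydroxyl, held over C3' by the Z alkene, adds there, forming the C3'–O bond and closing the 2,2-dimethylpyran ring as dienone 11, whose C3'–H enolises irreversibly to the arene. The closest known reactions are iodine(III) oxidative dearomatisations of guaiacols and 4-substituted phenols with capture by a tethered alcohol (spiroetherification, ortho-quinone monoketal formation); the difference is capture at an unsubstituted ortho carbon followed by rearomatisation. The ring closure is six-membered and annulative, 6-endo with respect to the C2'–C3' bond of the dienyl cation, which lies in the new ring. No stereocentre results, because the sp3 carbon of 11 is lost on tautomerisation. The step needs attack at C3' and not at C1' or C5': the tether cannot reach C5', C1' is quaternary and flanked by the chromone, and adducts at C1' or C5' cannot aromatise and can re-ionise in the fluoro-alcohol medium, whereas the C3' adduct leaves the equilibrium by tautomerisation. One equivalent of oxidant, high dilution, bicarbonate and low temperature protect the acid-labile tertiary allylic alcohol and limit over-oxidation of the more electron-rich product.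

**Compound list**

1 | 1-(2,4-dihydroxyphenyl)ethan-1-one (resacetophenone) | CC(=O)c1ccc(O)cc1O | starting material
2 | 1-[2-hydroxy-4-(methoxymethoxy)phenyl]ethan-1-one | CC(=O)c1ccc(OCOC)cc1O | intermediate
3 | 2-bromo-4-hydroxy-5-methoxybenzaldehyde (6-bromovanillin) | COc1cc(C=O)c(Br)cc1O | starting material
4 | 2-bromo-5-methoxy-4-(methoxymethoxy)benzaldehyde | COCOc1cc(Br)c(C=O)cc1OC | intermediate
5 | (E)-3-[2-bromo-5-methoxy-4-(methoxymethoxy)phenyl]-1-[2-hydroxy-4-(methoxymethoxy)phenyl]prop-2-en-1-one | COCOc1ccc(C(=O)/C=C/c2cc(OC)c(OCOC)cc2Br)c(O)c1 | intermediate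
6 | 2-[2-bromo-5-methoxy-4-(methoxymethoxy)phenyl]-1-[2-hydroxy-4-(methoxymethoxy)phenyl]-3,3-dimethoxypropan-1-one (racemic) | COCOc1ccc(C(=O)C(C(OC)OC)c2cc(OC)c(OCOC)cc2Br)c(O)c1 | intermediate
7 | 3-(2-bromo-4-hydroxy-5-methoxyphenyl)-7-hydroxy-4H-chromen-4-one | COc1cc(-c2coc3cc(O)ccc3c2=O)c(Br)cc1O | intermediate
8 | 2-methylbut-3-yn-2-ol | CC(C)(O)C#C | starting material
9 | 7-hydroxy-3-[4-hydroxy-2-(3-hydroxy-3-methylbut-1-yn-1-yl)-5-methoxyphenyl]-4H-chromen-4-one | COc1cc(-c2coc3cc(O)ccc3c2=O)c(C#CC(C)(C)O)cc1O | intermediate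
10 | 7-hydroxy-3-{4-hydroxy-2-[(Z)-3-hydroxy-3-methylbut-1-en-1-yl]-5-methoxyphenyl}-4H-chromen-4-one | COc1cc(-c2coc3cc(O)ccc3c2=O)c(/C=C\C(C)(C)O)cc1O | intermediate
11 | 7-hydroxy-3-(7-methoxy-2,2-dimethyl-8-oxo-8,8a-dihydro-2H-chromen-5-yl)-4H-chromen-4-one (dienone tautomer, racemic at C8a, not isolated) | COC1=CC(-c2coc3cc(O)ccc3c2=O)=C4C=CC(C)(C)OC4C1=O | intermediate
12 | 7-hydroxy-3-(8-hydroxy-7-methoxy-2,2-dimethyl-2H-chromen-5-yl)-4H-chromen-4-one | COc1cc(-c2coc3cc(O)ccc3c2=O)c2c(c1O)OC(C)(C)C=C2 | target

**Step count**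

Total steps: 8. Longest linear sequence: 7 (step 1 or step 2, then steps 3–8).

**Steps most likely to fail**

Step 8 (proposed new method). Three processes may defeat it:
- the phenoxonium ion may be captured at the para carbon C1' (or by acetate at C5'), giving quinol-type adducts that cannot aromatise;
- the product, a more electron-rich 2,6-dioxygenated phenol, may be oxidised further;
- the tertiary allylic alcohol may ionise in the fluoro-alcohol medium, leading to diene formation or Z/E isomerisation.

The fallback uses known chemistry and sets out from 10. Teuber oxidation with Frémy's salt (KH2PO4-buffered acetone–water, 0 °C) should oxidise only the para-blocked guaiacol ring at its free ortho carbon C3'. This would give 3-[(Z)-3-hydroxy-3-methylbut-1-en-1-yl]-4-(7-hydroxy-4-oxo-4H-chromen-3-yl)-6-methoxycyclohexa-3,5-diene-1,2-dione F1. F1 would be reduced in the same flask with aqueous Na2S2O4 to the catechol 3-{3,4-dihydroxy-2-[(Z)-3-hydroxy-3-methylbut-1-en-1-yl]-5-methoxyphenyl}-7-hydroxy-4H-chromen-4-one F2. Mild acid (PPTS, CH2Cl2, rt to 40 °C) should then effect the classical cyclodehydration of an ortho-(Z-3-hydroxy-3-methylbutenyl)phenol, in which only the C3' hydroxyl can reach the allylic cation. The route is rejoined at 12.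

Step 4. A methoxymethyl group may be lost early in the nitric-acid-releasing thallium medium, exposing a phenol to the oxidant. Migration of the ortho-bromo aryl ring may also be slow, so that solvent addition or aurone-type cyclisation at the free 2'-phenol competes.

The fallback sets out from 5 and closes the pyranone ring before the shift. Oxa-Michael cyclisation (NaOAc, EtOH, reflux) would give the flavanone 2-[2-bromo-5-methoxy-4-(methoxymethoxy)phenyl]-7-(methoxymethoxy)chroman-4-one F3. The iodine(III)-mediated oxidative 2,3-aryl migration of flavanones (PhI(OH)OTs, HC(OMe)3, rt to 50 °C) should convert F3 into 3-[2-bromo-5-methoxy-4-(methoxymethoxy)phenyl]-7-(methoxymethoxy)-4H-chromen-4-one F4. Hydrolysis of the two acetals (10 % aq HCl, MeOH, 60 °C) rejoins the route at 7.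

Step 6. Oxidative addition into the electron-rich, ortho-substituted C–Br bond may be slow in a substrate that is present as a phenoxide salt, so that alkyne homocoupling and catalyst decay outrun the cross-coupling.

The fallback sets out from 7 and masks both phenols as electron-withdrawing esters. Acylation (PivCl, Et3N, DMAP, CH2Cl2) would give 3-[2-bromo-5-methoxy-4-(pivaloyloxy)phenyl]-4-oxo-4H-chromen-7-yl pivalate F5, which is soluble, free of phenoxide and less electron-rich at the C–Br bond. Sonogashira coupling with 8 (PdCl2(PPh3)2, CuI, Et3N, THF, 65 °C) should then give 3-[2-(3-hydroxy-3-methylbut-1-yn-1-yl)-5-methoxy-4-(pivaloyloxy)phenyl]-4-oxo-4H-chromen-7-yl pivalate F6. Methanolysis (K2CO3, MeOH, 0 °C to rt, under argon) rejoins the route at 9.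

**Further compounds**

F1 | step 8 | 3-[(Z)-3-hydroxy-3-methylbut-1-en-1-yl]-4-(7-hydroxy-4-oxo-4H-chromen-3-yl)-6-methoxycyclohexa-3,5-diene-1,2-dione | COC1=CC(-c2coc3cc(O)ccc3c2=O)=C(/C=C\C(C)(C)O)C(=O)C1=O
F2 | step 8 | 3-{3,4-dihydroxy-2-[(Z)-3-hydroxy-3-methylbut-1-en-1-yl]-5-methoxyphenyl}-7-hydroxy-4H-chromen-4-one | COc1cc(-c2coc3cc(O)ccc3c2=O)c(/C=C\C(C)(C)O)c(O)c1O
F3 | step 4 | 2-[2-bromo-5-methoxy-4-(methoxymethoxy)phenyl]-7-(methoxymethoxy)chroman-4-one | COCOc1ccc2c(c1)OC(CC2=O)c1cc(OC)c(OCOC)cc1Br
F4 | step 4 | 3-[2-bromo-5-methoxy-4-(methoxymethoxy)phenyl]-7-(methoxymethoxy)-4H-chromen-4-one | COCOc1ccc2c(c1)occ(-c1cc(OC)c(OCOC)cc1Br)c2=O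
F5 | step 6 | 3-[2-bromo-5-methoxy-4-(pivaloyloxy)phenyl]-4-oxo-4H-chromen-7-yl pivalate | COc1cc(-c2coc3cc(OC(=O)C(C)(C)C)ccc3c2=O)c(Br)cc1OC(=O)C(C)(C)C
F6 | step 6 | 3-[2-(3-hydroxy-3-methylbut-1-yn-1-yl)-5-methoxy-4-(pivaloyloxy)phenyl]-4-oxo-4H-chromen-7-yl pivalate | COc1cc(-c2coc3cc(OC(=O)C(C)(C)C)ccc3c2=O)c(C#CC(C)(C)O)cc1OC(=O)C(C)(C)C
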